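The decalin is unravelled (labdane numbering) by cutting the ring-fusion bond C5–C10 together with the C7=C8 double bond of ring B, which leads back to an acyclic keto enal carrying only the C3 silyloxy stereocentre. In the key step a base-mediated intramolecular Michael addition of the C10 ketone enolate to C5 of the enal closes ring A and forms C5–C10; aldol condensation of C8 onto the C7 aldehyde then closes ring B in the same flask. The step exploits the 1,5-relationship of C9 and C7 in ring B and the quaternary C10 flanked by the C4 gem-dimethyl group, and sets C5 and C10 from C3. The C9 side chain, from (S)-citronellol, is attached afterwards.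

Key step: step 5

Remark: labdane numbering is used (decalin C1–C10, ring A = C1–C5/C10, ring B = C5–C10; side chain C11–C15; CH3 groups C16 on C13, C17 on C8, C18/C19 on C4, C20 on C10; β = the face of C20). TBS = tert-butyldimethylsilyl. Compounds 5 and 7–9 are mixtures of epimers at the ketone α-carbon (future C10, re-enolised in step 5). In step 2 the ligand antipode is taken that gives the (S)-carbinol.

Step 1
Reactants: 1 pentan-3-one; 2 acrolein
Product: 5 4-methyl-5-oxoheptanal (racemic), via enamine 3 (not isolated), via adduct enamine 4 (not isolated)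
Conditions: pyrrolidine (1.2 equiv), TsOH (cat.), benzene, reflux (−H2O); then 2, MeCN, 0 °C → rt; then AcOH/NaOAc, H2O
Reagents that add atoms: water, O
Why: Stork enamine Michael addition of the symmetrical ketone to acrolein followed by hydrolysis should give the δ-keto aldehyde; the new α-centre needs no control because it is enolised again in step 5.

Step 2
Reactants: 5 4-methyl-5-oxoheptanal; 6 3-methylbuta-1,2-diene
Product: 7 (7S)-7-hydroxy-4,8,8-trimethyldec-9-en-3-one
Conditions: [Ir(cod)Cl]2 (2.5 mol%), (S)-SEGPHOS (5 mol%), 4-cyano-3-nitrobenzoic acid (10 mol%), Cs2CO3 (10 mol%), i-PrOH (2 equiv), 6 (3 equiv), THF, 50 °C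
Reagents that add atoms: none
Why: Krische iridium-catalysed transfer-hydrogenative reverse prenylation of the aldehyde should give the α,α-dimethyl homoallylic alcohol, the chiral Ir–SEGPHOS allyl complex setting C3 as S while the ketone stays untouched.

Step 3
Reactants: 7 (7S)-7-hydroxy-4,8,8-trimethyldec-9-en-3-one
Product: 8 (7S)-7-(TBSO)-4,8,8-trimethyldec-9-en-3-one
Conditions: TBSOTf, 2,6-lutidine, CH2Cl2, −78 → 0 °C
Reagents that add atoms: tert-butyldimethylsilyl trifluoromethanesulfonate CC(C)(C)[Si](C)(C)OS(=O)(=O)C(F)(F)F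
Why: Silylation of the hindered neopentylic alcohol with the silyl triflate protects O3 for steps 5 and 9–12 and supplies the bulky equatorial group used in step 5.

Step 4
Reactants: 8 (7S)-7-(TBSO)-4,8,8-trimethyldec-9-en-3-one; 2 acrolein
Product: 9 (2E,5S)-5-(TBSO)-4,4,8-trimethyl-9-oxoundec-2-enal
Conditions: 2 (5 equiv), second-generation Hoveyda–Grubbs catalyst RuCl2(H2IMes)(=CH-C6H4-2-Oi-Pr) (5 mol%), CH2Cl2, 40 °C
Reagents that add atoms: none
Why: Olefin cross-metathesis of the only alkene of 8 with the electron-poor partner acrolein should give the (E)-enal, E geometry being the usual outcome for enal cross-metathesis.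

Step 5
Reactants: 9 (2E,5S)-5-(TBSO)-4,4,8-trimethyl-9-oxoundec-2-enal
Product: 12 (4aS,6S,8aS)-6-(TBSO)-2,5,5,8a-tetramethyl-4a,5,6,7,8,8a-hexahydronaphthalen-1(4H)-one, via Michael adduct 10 (not isolated), via aldol adduct 11 (not isolated)
Conditions: KOH (0.5 equiv), MeOH/THF 1:4, 0.01 M, 0 → 50 °C
Reagents that add atoms: none
Why: Reversible enolisation of the ethyl ketone gives the tetrasubstituted C10 enolate, which adds to C5 of the tethered (E)-enal (intramolecular Michael addition, 6-(enolexo)-exo-trig, ring A, new bond C5–C10); the C8 enolate of keto aldehyde 10 then attacks the C7 aldehyde (6-(enolendo)-exo-trig aldol, ring B) and E1cB loss of water from 11 gives the C7=C8 enone. The closest known reaction type is the Robinson annulation (Michael addition, then aldol condensation), here with both events intramolecular so that an acyclic chain folds into the trans-decalin. C5 and C10 are set in the chair-like Michael transition state by the C3 centre: the OTBS group and the enal arm on C5 are equatorial, and of the two groups on C10 the bulky enolate unit avoids the 1,3-diaxial contact with the axial C4 methyl, so the C10 methyl ends axial and anti to H5. Regiochemistry is secured by ring size, since only the C10 enolate reaches C5 through a six-membered transition state (the C8 enolate would need an eight-membered one) and in 10 only C8 reaches the aldehyde through a six-membered ring (C6 would close a four-membered ring), while the undefined α-centre of 9 is erased. Competing 1,2-addition and intermolecular aldol reactions are held back by high dilution, and the irreversible dehydration drains the reversible Michael equilibrium towards 12.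

Step 6
Reactants: 13 (S)-citronellol
Product: 14 (S)-tert-butyl[(3,7-dimethyloct-6-en-1-yl)oxy]dimethylsilane
Conditions: TBSCl, imidazole, DMF, rt
Reagents that add atoms: tert-butyldimethylsilyl chloride CC(C)(C)[Si](C)(C)Cl
Why: Standard silylation of the primary alcohol; this oxygen becomes O15 and the stereocentre becomes C13.

Step 7
Reactants: 14 (S)-tert-butyl[(3,7-dimethyloct-6-en-1-yl)oxy]dimethylsilane
Product: 16 (S)-6-(TBSO)-4-methylhexanoic acid, via aldehyde 15 (not isolated)
Conditions: RuCl3 (2 mol%), NaIO4 (4.1 equiv), MeCN/EtOAc/H2O, 0 °C → rt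
Reagents that add atoms: sodium periodate [Na+].[O-]I(=O)(=O)=O (oxygen, via RuO4); water, O
Why: Catalytic ruthenium tetroxide cleavage of the trisubstituted alkene should give acetone and the carboxylic acid without touching the remote stereocentre.

Step 8
Reactants: 16 (S)-6-(TBSO)-4-methylhexanoic acid
Product: 17 (R)-tert-butyl[(5-iodo-3-methylpentyl)oxy]dimethylsilane
Conditions: PhI(OAc)2, I2, cyclohexane, hν (W lamp), reflux
Reagents that add atoms: iodine II
Why: Hunsdiecker-type radical iododecarboxylation (hypervalent-iodine variant): the acyl hypoiodite loses CO2 and the primary radical is trapped by iodine, leaving the five-carbon C11–C15 unit (the descriptor changes to R by priority only).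

Step 9
Reactants: 17 (R)-tert-butyl[(5-iodo-3-methylpentyl)oxy]dimethylsilane; 12 bicyclic enone
Product: 19 3β,15-bis(TBSO)-labd-7-en-9-ol, via organolithium 18 (not isolated)
Conditions: 17, t-BuLi (2.1 equiv), Et2O, −78 °C; then 12, CeCl3 (anhydrous), THF, −78 °C; aq. NH4Cl
Reagents that add atoms: none
Why: Lithium–iodine exchange and cerium-mediated 1,2-addition of the primary alkyl to the hindered C9 carbonyl (organocerium suppresses enolisation) should give the tertiary allylic alcohol, whose C9 configuration is irrelevant because C9 becomes sp2 in step 10.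

Step 10
Reactants: 19 3β,15-bis(TBSO)-labd-7-en-9-ol
Product: 20 3β,15-bis(TBSO)-labd-8-en-7-one
Conditions: pyridinium chlorochromate [C5H5NH][CrO3Cl] (3 equiv), NaOAc, 4 Å MS, CH2Cl2, rt
Reagents that add atoms: pyridinium chlorochromate [O-][Cr](=O)(=O)Cl.c1cc[nH+]cc1 (carbonyl oxygen)
Why: Babler–Dauben oxidative 1,3-transposition: the chromate ester of the tertiary allylic alcohol shifts by [3,3] rearrangement to C7 and is oxidised, giving the C8=C9 enone with the side chain on C9.

Step 11
Reactants: 20 3β,15-bis(TBSO)-labd-8-en-7-one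
Product: 22 3β,15-bis(TBSO)-labd-7-en-7-yl trifluoromethanesulfonate (9α-H), via lithium enolate 21 (not isolated)
Conditions: Li (2.2 equiv), NH3(l)/THF, t-BuOH (1 equiv), −78 °C; NH3 removed; PhNTf2, THF, −78 → 0 °C; aq. NH4Cl
Reagents that add atoms: N-phenylbis(trifluoromethanesulfonimide) O=S(=O)(N(c1ccccc1)S(=O)(=O)C(F)(F)F)C(F)(F)F
Why: Birch-type dissolving-metal reduction of the enone with axial protonation at C9 (H9 α, anti to the C10 methyl, side chain equatorial β) gives the regiodefined C7–C8 enolate, which is trapped as the enol triflate.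

Step 12
Reactants: 22 3β,15-bis(TBSO)-labd-7-en-7-yl trifluoromethanesulfonate
Product: 23 3β,15-bis(TBSO)-labd-7-ene
Conditions: Pd(OAc)2 (5 mol%), PPh3 (10 mol%), HCO2H, n-Bu3N, DMF, 60 °C
Reagents that add atoms: none
Why: Palladium-catalysed formate reduction of the enol triflate (oxidative addition to zerovalent palladium, hydride from formate with loss of CO2, reductive elimination) should replace OTf by H and leave the double bond at C7=C8.

Step 13
Reactants: 23 3β,15-bis(TBSO)-labd-7-ene
Product: 24 labd-7-ene-3β,15-diol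
Conditions: n-Bu4NF (5 equiv), THF, 50 °C; aq. NH4Cl
Reagents that add atoms: none
Why: Fluoride-mediated cleavage of both silyl ethers; no stereocentre is affected.

Step 14
Reactants: 24 labd-7-ene-3β,15-diol
Product: 25 3β-hydroxylabd-7-en-15-yl acetate (target)
Conditions: AcCl (1.05 equiv), 2,4,6-collidine, CH2Cl2, −78 °C
Reagents that add atoms: acetyl chloride CC(=O)Cl
Why: Selective O-acylation of the primary alcohol; the neopentylic secondary 3-OH next to the C4 gem-dimethyl group should not react at −78 °C.

Compound list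
1 | pentan-3-one | CCC(=O)CC | starting material
2 | acrolein (prop-2-enal) | C=CC=O | starting material
3 | 1-(pent-2-en-3-yl)pyrrolidine | CC=C(CC)N1CCCC1 | intermediate
4 | 4-methyl-5-(pyrrolidin-1-yl)hept-5-enal | CC=C(N1CCCC1)C(C)CCC=O | intermediate
5 | 4-methyl-5-oxoheptanal (racemic) | CCC(=O)C(C)CCC=O | intermediate
6 | 3-methylbuta-1,2-diene (1,1-dimethylallene) | CC(C)=C=C | starting material
7 | (7S)-7-hydroxy-4,8,8-trimethyldec-9-en-3-one (both C4 epimers) | C=CC(C)(C)[C@@H](O)CCC(C)C(=O)CC | intermediate
8 | (7S)-7-[(tert-butyldimethylsilyl)oxy]-4,8,8-trimethyldec-9-en-3-one (both C4 epimers) | C=CC(C)(C)[C@@H](O[Si](C)(C)C(C)(C)C)CCC(C)C(=O)CC | intermediate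
9 | (2E,5S)-5-[(tert-butyldimethylsilyl)oxy]-4,4,8-trimethyl-9-oxoundec-2-enal (both C8 epimers) | O=C/C=C/C(C)(C)[C@@H](O[Si](C)(C)C(C)(C)C)CCC(C)C(=O)CC | intermediate
10 | Michael adduct, 2-[3-(TBSO)-2,2,6-trimethyl-6-propanoylcyclohexyl]acetaldehyde (3β-OTBS, 5α-H, 10β-CH3; OTBS, CH2CHO and propanoyl equatorial) | O=CC[C@H]1C(C)(C)[C@@H](O[Si](C)(C)C(C)(C)C)CC[C@]1(C)C(=O)CC | intermediate
11 | aldol adduct, 3β-(TBSO)-7-hydroxy-4,4,8,10-tetramethyl-trans-decalin-9-one (5α-H, 10β-CH3; C7 and C8 undefined) | O=C1C(C)C(O)C[C@H]2C(C)(C)[C@@H](O[Si](C)(C)C(C)(C)C)CC[C@]12C | intermediate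
12 | (4aS,6S,8aS)-6-[(tert-butyldimethylsilyl)oxy]-2,5,5,8a-tetramethyl-4a,5,6,7,8,8a-hexahydronaphthalen-1(4H)-one (trans-fused; 9-oxo, C7=C8, 3β-OTBS, 5α-H, 10β-CH3) | O=C1C(C)=CC[C@H]2C(C)(C)[C@@H](O[Si](C)(C)C(C)(C)C)CC[C@]12C | intermediate
13 | (S)-citronellol, (3S)-3,7-dimethyloct-6-en-1-ol | OCC[C@@H](C)CCC=C(C)C | starting material
14 | (S)-tert-butyl[(3,7-dimethyloct-6-en-1-yl)oxy]dimethylsilane | CC(C)(C)[Si](C)(C)OCC[C@@H](C)CCC=C(C)C | intermediate
15 | (S)-6-[(tert-butyldimethylsilyl)oxy]-4-methylhexanal | CC(C)(C)[Si](C)(C)OCC[C@@H](C)CCC=O | intermediate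
16 | (S)-6-[(tert-butyldimethylsilyl)oxy]-4-methylhexanoic acid | CC(C)(C)[Si](C)(C)OCC[C@@H](C)CCC(=O)O | intermediate
17 | (R)-tert-butyl[(5-iodo-3-methylpentyl)oxy]dimethylsilane | CC(C)(C)[Si](C)(C)OCC[C@@H](C)CCI | intermediate
18 | [(3S)-5-[(tert-butyldimethylsilyl)oxy]-3-methylpentyl]lithium | CC(C)(C)[Si](C)(C)OCC[C@@H](C)CC[Li] | intermediate
19 | 3β,15-bis(TBSO)-labd-7-en-9-ol (5α-H, 10β-CH3, 13S; C9 undefined) | CC(C)(C)[Si](C)(C)OCC[C@@H](C)CCC1(O)C(C)=CC[C@H]2C(C)(C)[C@@H](O[Si](C)(C)C(C)(C)C)CC[C@]12C | intermediate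
20 | 3β,15-bis(TBSO)-labd-8-en-7-one (5α-H, 10β-CH3, 13S) | CC(C)(C)[Si](C)(C)OCC[C@@H](C)CCC1=C(C)C(=O)C[C@H]2C(C)(C)[C@@H](O[Si](C)(C)C(C)(C)C)CC[C@]12C | intermediate
21 | lithium 3β,15-bis(TBSO)-labd-7-en-7-olate (9α-H) | CC(C)(C)[Si](C)(C)OCC[C@@H](C)CC[C@H]1C(C)=C(O[Li])C[C@H]2C(C)(C)[C@@H](O[Si](C)(C)C(C)(C)C)CC[C@]12C | intermediate
22 | 3β,15-bis(TBSO)-labd-7-en-7-yl trifluoromethanesulfonate (5α-H, 9α-H, 10β-CH3, 13S) | CC(C)(C)[Si](C)(C)OCC[C@@H](C)CC[C@H]1C(C)=C(OS(=O)(=O)C(F)(F)F)C[C@H]2C(C)(C)[C@@H](O[Si](C)(C)C(C)(C)C)CC[C@]12C | intermediate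
23 | 3β,15-bis(TBSO)-labd-7-ene (3S,5R,9S,10R,13S) | CC(C)(C)[Si](C)(C)OCC[C@@H](C)CC[C@H]1C(C)=CC[C@H]2C(C)(C)[C@@H](O[Si](C)(C)C(C)(C)C)CC[C@]12C | intermediate
24 | labd-7-ene-3β,15-diol (3S,5R,9S,10R,13S) | OCC[C@@H](C)CC[C@H]1C(C)=CC[C@H]2C(C)(C)[C@@H](O)CC[C@]12C | intermediate
25 | 3β-hydroxylabd-7-en-15-yl acetate (3S,5R,9S,10R,13S), CNP0128233.1 | CC(=O)OCC[C@@H](C)CC[C@H]1C(C)=CC[C@H]2C(C)(C)[C@@H](O)CC[C@]12C | target

Total step count: 14. Longest linear sequence: 11 steps (steps 1–5 and 9–14, from pentan-3-one); the side-chain branch (steps 6–8) has 3 steps.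

Steps most likely to fail

Step 5 (key step). The tetrasubstituted enolate has to attack a neopentylic β-carbon, so ring closure may be slower than retro-Michael reaction and intermolecular aldol oligomerisation of the enal. A looser transition state could also erode the axial/equatorial choice at C10 and give cis-fused material. The fallback separates the two ring closures and uses a neutral, irreversible conjugate addition. From 9, soft enolisation (TMSOTf, Et3N, CH2Cl2, equilibrating conditions) gives the tetrasubstituted trimethylsilyl enol ether F1. TiCl4 (CH2Cl2, −78 °C) then triggers an intramolecular Mukaiyama–Michael addition to give keto aldehyde 10, isolated this time. KOH/MeOH closes ring B by aldol condensation and the route is rejoined at 12.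

Step 4. Initiation at the vinyl group on the quaternary carbon may be slow, so that self-metathesis or polymerisation of acrolein and catalyst decay use up the catalyst before cross-metathesis occurs. The fallback sets out from 8: ozonolysis (O3, CH2Cl2/MeOH, −78 °C; PPh3) gives the neopentylic aldehyde F2, and Wittig olefination with (triphenylphosphoranylidene)acetaldehyde (toluene, 90 °C) rejoins the route at 9.

Step 2. Keto aldehyde 5 may be lost by base-promoted intramolecular aldol condensation (ketone CH2 onto the aldehyde) during the warm, carbonate-buffered coupling, and enantiofacial control may be incomplete. The fallback avoids the free keto aldehyde. From 1, enolate alkylation with oxetane (LiN(i-Pr)2, THF, −78 °C; oxetane, BF3·OEt2) gives keto alcohol F3. This is reverse-prenylated with 6 from the alcohol oxidation level (same iridium catalyst, no i-PrOH, the transient aldehyde staying at low concentration), and the route is rejoined at 7.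

Further compounds
F1 | step 5 | (2E,5S)-5-[(tert-butyldimethylsilyl)oxy]-4,4,8-trimethyl-9-[(trimethylsilyl)oxy]undeca-2,8-dienal | O=C/C=C/C(C)(C)[C@@H](O[Si](C)(C)C(C)(C)C)CCC(C)=C(CC)O[Si](C)(C)C
F2 | step 4 | (3S)-3-[(tert-butyldimethylsilyl)oxy]-2,2,6-trimethyl-7-oxononanal | O=CC(C)(C)[C@@H](O[Si](C)(C)C(C)(C)C)CCC(C)C(=O)CC
F3 | step 2 | 7-hydroxy-4-methylheptan-3-one (racemic) | CCC(=O)C(C)CCCO
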